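**Retrosynthetic overview**
1. Target 13 ← global O-demethylation of its 5,7,5'',7''-tetramethyl ether 12.
2. 12 ← fluoride release from dioxasilepine 11 ← key step: silicon-tethered intramolecular Pd-catalysed C–H arylation of the unsymmetrical bis(aryloxy)silane 10. This forms the 3',3'''-biaryl bond between two complete isoflavones with no boron or tin partner, and the tether enforces cross-selectivity.
3. 10 ← tBu2Si(OTf)2 + bromo-isoflavone 8 + chloro-isoflavone 5, silylated one after the other.
4. 5 and 8 ← one-pot Friedel–Crafts acylation / C1 annulation of phenols 2 and 1 with arylacetic acids 3 and 6; 2 ← chlorination of 1, so Cl is placed before the ring is built.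
5. Ring order: the two pyranone rings first (one per half), then the transient seven-membered silepine that makes the biaryl bond, then ring-opening of the silepine.

Assumption: the target has no stereocentre and its 2,2'-dihydroxybiaryl axis carries only two small ortho groups and rotates freely, so it is one achiral compound and no stereocontrol is needed.

**Step 1**
Reactants: 1 3,5-dimethoxyphenol
Product: 2 2-chloro-3,5-dimethoxyphenol
Conditions: SO2Cl2 (1.0 equiv), CHCl3, 0 °C to rt; chromatography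
Reagents that add atoms: sulfuryl chloride O=S(=O)(Cl)Cl
Why: Electrophilic aromatic chlorination of the electron-rich phenol goes mainly at the two equivalent positions ortho to OH (each also para to an OMe), which are less hindered than C4 between the two methoxy groups, and the symmetric 4-chloro isomer is removed by chromatography.

**Step 2**
Reactants: 2 2-chloro-3,5-dimethoxyphenol + 3 4-hydroxyphenylacetic acid
Product: 5 8-chloro-3-(4-hydroxyphenyl)-5,7-dimethoxy-4H-chromen-4-one, via deoxybenzoin 4 (not isolated)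
Conditions: BF3·OEt2 (solvent), 85 °C; then DMF, MsCl, 50 to 90 °C; aq. NaOAc work-up
Reagents that add atoms: N,N-dimethylformamide CN(C)C=O
Why: One-pot deoxybenzoin isoflavone synthesis in which BF3-mediated Friedel–Crafts (Fries-type) acylation takes the only free position ortho to the phenol OH, the DMF/MsCl Vilsmeier-type reagent then formylates the active methylene, and ring closure through the single free A-ring OH (the one next to Cl) fixes chlorine at C8.

**Step 3**
Reactants: 1 3,5-dimethoxyphenol + 6 3-bromo-4-hydroxyphenylacetic acid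
Product: 8 3-(3-bromo-4-hydroxyphenyl)-5,7-dimethoxy-4H-chromen-4-one, via deoxybenzoin 7 (not isolated)
Conditions: BF3·OEt2 (solvent), 85 °C; then DMF, MsCl, 50 to 90 °C; aq. NaOAc work-up
Reagents that add atoms: N,N-dimethylformamide CN(C)C=O
Why: The same one-pot Friedel–Crafts acylation / Vilsmeier-type annulation, with the chelated BF3 complex directing C-acylation ortho to the phenol OH and the aryl bromide inert to the Lewis-acid conditions.

**Step 4**
Reactants: 8 3-(3-bromo-4-hydroxyphenyl)-5,7-dimethoxy-4H-chromen-4-one + 5 8-chloro-3-(4-hydroxyphenyl)-5,7-dimethoxy-4H-chromen-4-one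
Product: 10 [2-bromo-4-(5,7-dimethoxy-4-oxo-4H-chromen-3-yl)phenoxy][4-(8-chloro-5,7-dimethoxy-4-oxo-4H-chromen-3-yl)phenoxy]di-tert-butylsilane, via silyl triflate 9 (not isolated)
Conditions: tBu2Si(OTf)2 (1.0 equiv), 2,6-lutidine, CH2Cl2, −78 to 0 °C (8 added slowly); then 5, DMAP (cat.), rt to 40 °C
Reagents that add atoms: di-tert-butylsilyl bis(trifluoromethanesulfonate) CC(C)(C)[Si](OS(=O)(=O)C(F)(F)F)(OS(=O)(=O)C(F)(F)F)C(C)(C)C
Why: Sequential O-silylation (temporary silicon tether) in which the first triflate is displaced fast at low temperature by the hindered ortho-bromophenol, while the second, shielded by two tert-butyl groups and the aryloxy group, reacts only on warming with the unhindered phenol 5, giving the unsymmetrical bis(aryloxy)silane.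

**Step 5**
Reactants: 10 the unsymmetrical bis(aryloxy)di-tert-butylsilane
Product: 12 8-chloro-3-{3-[5-(5,7-dimethoxy-4-oxo-4H-chromen-3-yl)-2-hydroxyphenyl]-4-hydroxyphenyl}-5,7-dimethoxy-4H-chromen-4-one, via dioxasilepine 11 (not isolated)
Conditions: Pd(OAc)2 (10 mol %), PPh3 (20 mol %), PivOH (30 mol %), Cs2CO3 (1.5 equiv), p-xylene, 140 °C; filter, concentrate; then TBAF, AcOH, THF, 0 °C to rt
Reagents that add atoms: none
Why: Silicon-tethered intramolecular Pd-catalysed direct C–H arylation, in which oxidative addition into C–Br, pivalate-assisted concerted metalation–deprotonation of the only C–H in reach (ortho to the second Si–O, both ortho positions being equivalent) and reductive elimination close the seven-membered dioxasilepine, so only the cross-biaryl can form; buffered fluoride then cleaves both Si–O bonds, and the hindered electron-rich C8–Cl is inert to Pd/PPh3.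

**Step 6**
Reactants: 12 the tetra-O-methyl ether of the target
Product: 13 Bisoflavolin N
Conditions: BBr3 (12 equiv), CH2Cl2, −78 °C to rt; then MeOH/H2O
Reagents that add atoms: none
Why: Lewis-acid ether cleavage (BBr3 demethylation) in which the chelated 5-OMe groups cleave first and the 7-OMe groups on warming, while the aryl chloride, the biaryl bond and both pyranone rings are stable under anhydrous acidic conditions.

**Compound list**
1 | 3,5-dimethoxyphenol | COc1cc(O)cc(OC)c1 | starting material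
2 | 2-chloro-3,5-dimethoxyphenol | COc1cc(O)c(Cl)c(OC)c1 | intermediate
3 | 4-hydroxyphenylacetic acid | OC(=O)Cc1ccc(O)cc1 | starting material
4 | 1-(3-chloro-2-hydroxy-4,6-dimethoxyphenyl)-2-(4-hydroxyphenyl)ethan-1-one (deoxybenzoin) | COc1cc(OC)c(C(=O)Cc2ccc(O)cc2)c(O)c1Cl | intermediate
5 | 8-chloro-3-(4-hydroxyphenyl)-5,7-dimethoxy-4H-chromen-4-one | COc1cc(OC)c2c(c1Cl)occ(-c3ccc(O)cc3)c2=O | intermediate
6 | 3-bromo-4-hydroxyphenylacetic acid | OC(=O)Cc1ccc(O)c(Br)c1 | starting material
7 | 2-(3-bromo-4-hydroxyphenyl)-1-(2-hydroxy-4,6-dimethoxyphenyl)ethan-1-one (deoxybenzoin) | COc1cc(O)c(C(=O)Cc2ccc(O)c(Br)c2)c(OC)c1 | intermediate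
8 | 3-(3-bromo-4-hydroxyphenyl)-5,7-dimethoxy-4H-chromen-4-one | COc1cc(OC)c2c(c1)occ(-c3ccc(O)c(Br)c3)c2=O | intermediate
9 | [2-bromo-4-(5,7-dimethoxy-4-oxo-4H-chromen-3-yl)phenoxy]di-tert-butylsilyl trifluoromethanesulfonate | COc1cc(OC)c2c(c1)occ(-c3ccc(O[Si](OS(=O)(=O)C(F)(F)F)(C(C)(C)C)C(C)(C)C)c(Br)c3)c2=O | intermediate
10 | [2-bromo-4-(5,7-dimethoxy-4-oxo-4H-chromen-3-yl)phenoxy][4-(8-chloro-5,7-dimethoxy-4-oxo-4H-chromen-3-yl)phenoxy]di-tert-butylsilane | COc1cc(OC)c2c(c1)occ(-c3ccc(O[Si](Oc4ccc(-c5coc6c(Cl)c(OC)cc(OC)c6c5=O)cc4)(C(C)(C)C)C(C)(C)C)c(Br)c3)c2=O | intermediate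
11 | 6,6-di-tert-butyl-2-(8-chloro-5,7-dimethoxy-4-oxo-4H-chromen-3-yl)-10-(5,7-dimethoxy-4-oxo-4H-chromen-3-yl)dibenzo[d,f][1,3,2]dioxasilepine | COc1cc(OC)c2c(c1)occ(-c3ccc4O[Si](C(C)(C)C)(C(C)(C)C)Oc5ccc(-c6coc7c(Cl)c(OC)cc(OC)c7c6=O)cc5-c4c3)c2=O | intermediate
12 | 8-chloro-3-{3-[5-(5,7-dimethoxy-4-oxo-4H-chromen-3-yl)-2-hydroxyphenyl]-4-hydroxyphenyl}-5,7-dimethoxy-4H-chromen-4-one | COc1cc(OC)c2c(c1)occ(-c3ccc(O)c(-c4cc(-c5coc6c(Cl)c(OC)cc(OC)c6c5=O)ccc4O)c3)c2=O | intermediate
13 | Bisoflavolin N, 8-chloro-3-{3-[5-(5,7-dihydroxy-4-oxo-4H-chromen-3-yl)-2-hydroxyphenyl]-4-hydroxyphenyl}-5,7-dihydroxy-4H-chromen-4-one | O=c1c(-c2ccc(O)c(-c3cc(-c4coc5c(Cl)c(O)cc(O)c5c4=O)ccc3O)c2)coc2cc(O)cc(O)c12 | target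

**Step count**
Total steps: 6. Longest linear sequence: 5 steps (1 → 2 → 5 → 10 → 12 → 13; step 3 is the convergent branch).

**Three steps most likely to fail, with fallbacks**

Step 5, the key C–H arylation, may give protodebromination or fail to cyclometalate on this large substrate. The fallback gives up the tether and joins the halves by a conventional Suzuki coupling. It sets out from 5 and 8. NIS with catalytic TsOH in MeCN iodinates 5 ortho to the phenol (C8 is already blocked by Cl) to give 8-chloro-3-(4-hydroxy-3-iodophenyl)-5,7-dimethoxy-4H-chromen-4-one F1. Miyaura borylation of 8 (B2pin2, PdCl2(dppf), KOAc, dioxane, 90 °C) gives 3-[4-hydroxy-3-(4,4,5,5-tetramethyl-1,3,2-dioxaborolan-2-yl)phenyl]-5,7-dimethoxy-4H-chromen-4-one F2. Coupling F1 with F2 (PdCl2(dppf), K3PO4, dioxane/H2O, 80 °C) comes back to the route at 12.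

Step 4, the unsymmetrical silane, may give the symmetric bis-ether of 8 or a sluggish second substitution. The fallback builds the tether from a hydrosilane instead of the bis-triflate and starts on the other half. It sets out from 5. tBu2SiHCl with imidazole in DMF gives di-tert-butyl[4-(8-chloro-5,7-dimethoxy-4-oxo-4H-chromen-3-yl)phenoxy]silane F3. NBS in CH2Cl2 at 0 °C turns Si–H into Si–Br (C8 of this half already carries Cl, so the A ring is not brominated) to give bromo(di-tert-butyl)[4-(8-chloro-5,7-dimethoxy-4-oxo-4H-chromen-3-yl)phenoxy]silane F4. F4 and phenol 8 with imidazole in DMF come back to the route at 10.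

Step 2, the one-pot acylation/annulation on the deactivated chlorophenol, may stall or give formylated by-products. The fallback makes the C3–aryl bond by cross-coupling on a preformed chromone. It sets out from 2. Ac2O in BF3·OEt2 gives 1-(3-chloro-2-hydroxy-4,6-dimethoxyphenyl)ethan-1-one F5. DMF-DMA at 95 °C gives (E)-1-(3-chloro-2-hydroxy-4,6-dimethoxyphenyl)-3-(dimethylamino)prop-2-en-1-one F6. I2 in CHCl3 cyclises it to 8-chloro-3-iodo-5,7-dimethoxy-4H-chromen-4-one F7. Suzuki coupling of F7 with 4-hydroxyphenylboronic acid (Pd(PPh3)4, Na2CO3, DME/H2O, 70 °C) comes back to the route at 5.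

**Further compounds**
F1 | step 5 | 8-chloro-3-(4-hydroxy-3-iodophenyl)-5,7-dimethoxy-4H-chromen-4-one | COc1cc(OC)c2c(c1Cl)occ(-c3ccc(O)c(I)c3)c2=O
F2 | step 5 | 3-[4-hydroxy-3-(4,4,5,5-tetramethyl-1,3,2-dioxaborolan-2-yl)phenyl]-5,7-dimethoxy-4H-chromen-4-one | COc1cc(OC)c2c(c1)occ(-c3ccc(O)c(B4OC(C)(C)C(C)(C)O4)c3)c2=O
F3 | step 4 | di-tert-butyl[4-(8-chloro-5,7-dimethoxy-4-oxo-4H-chromen-3-yl)phenoxy]silane | COc1cc(OC)c2c(c1Cl)occ(-c3ccc(O[SiH](C(C)(C)C)C(C)(C)C)cc3)c2=O
F4 | step 4 | bromo(di-tert-butyl)[4-(8-chloro-5,7-dimethoxy-4-oxo-4H-chromen-3-yl)phenoxy]silane | COc1cc(OC)c2c(c1Cl)occ(-c3ccc(O[Si](Br)(C(C)(C)C)C(C)(C)C)cc3)c2=O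
F5 | step 2 | 1-(3-chloro-2-hydroxy-4,6-dimethoxyphenyl)ethan-1-one | CC(=O)c1c(O)c(Cl)c(OC)cc1OC
F6 | step 2 | (E)-1-(3-chloro-2-hydroxy-4,6-dimethoxyphenyl)-3-(dimethylamino)prop-2-en-1-one | CN(C)/C=C/C(=O)c1c(O)c(Cl)c(OC)cc1OC
F7 | step 2 | 8-chloro-3-iodo-5,7-dimethoxy-4H-chromen-4-one | COc1cc(OC)c2c(c1Cl)occ(I)c2=O
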